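**Plan**

1. Retrosynthesis: the C–Br bond goes back to an alkenyl bromide and a ring-A ketone, the trans-diol to a ring-A alkene. Ring A is then cut at the two bonds flanking its CH2–CH(OH) unit, which leaves a tricyclic 4-alkynal and acetylene.
2. The alkynal goes back to a trans-fused γ-lactone. Ring B and the norbornane are cut together by an intramolecular Diels–Alder reaction; the diene arm comes from a B-alkyl Suzuki coupling and the lactone from furan-2(5H)-one.
3. Forward order: lactone with both arms (steps 1–6), ring B and both norbornane rings in one cycloaddition (step 7), adjustment to the alkynal (steps 8–14), ring A by rhodium-catalysed [4+2] annulation (step 15), diol and bromide (steps 16–19).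
4. Stereochemistry: a rhodium/(R)-BINAP conjugate addition sets the first center and two enolate substitutions trans to it set the quaternary carbon. The trans-lactone, the exo tether and the (E)-alkene fix four centers in the cycloaddition, and exo hydrogenation sets the isopropyl center. Epoxidation anti to the axial methyl with diaxial opening sets the diol, and hydrogen-atom-transfer hydrogenation sets the equatorial bromide.
5. Enabling feature: in ring A the bromine-bearing carbon sits on the quaternary methyl-bearing ring-fusion carbon and the methyl carbinol carbon on the neighbouring ring-fusion CH. As formyl and ethynyl groups these two carbons form a 4-alkynal, and because the quaternary carbon has no hydrogen neither the acyl rhodium species nor the dienone can enolise or aromatise.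

Key step: step 15

Remark: the ligand enantiomer in step 2 is chosen by analogy with rhodium–BINAP additions to cyclic enones; if the sense of induction proves opposite, (S)-BINAP is used and nothing else changes.

**Route**

Step 1
Reactants: 1 ethynyl(dimethyl)phenylsilane; 2 pinacolborane
Product: 3 (E)-dimethyl(phenyl)[2-(4,4,5,5-tetramethyl-1,3,2-dioxaborolan-2-yl)ethenyl]silane
Conditions: Cp2Zr(H)Cl (5 mol %), Et3N (10 mol %), neat, 60 °C
Reagents that add atoms: none
Why: Zirconium-catalysed hydroboration of the terminal alkyne is a syn anti-Markovnikov addition (alkyne hydroboration) and should give only the (E)-1-boryl-2-silylethene.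

Step 2
Reactants: 3 (E)-alkenylboronate; 4 furan-2(5H)-one
Product: 5 (R)-4-[(E)-2-(dimethylphenylsilyl)ethenyl]oxolan-2-one
Conditions: [RhCl(C2H4)2]2 (1.5 mol %), (R)-BINAP (3.3 mol %), KOH (0.2 equiv), dioxane–H2O 10:1, 50 °C
Reagents that add atoms: none
Why: Rhodium-catalysed asymmetric 1,4-addition of an alkenylboron reagent to an unsaturated lactone (Hayashi–Miyaura reaction); the (R)-BINAP-bound alkenylrhodium should add to one face of the butenolide and set the (R) center from which all later centers are relayed.

Step 3
Reactants: 5 (R)-lactone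
Product: 6 (3S,4R)-3-methyl-4-[(E)-2-(dimethylphenylsilyl)ethenyl]oxolan-2-one
Conditions: LiN(iPr)2, THF, –78 °C; MeI, –78 to –40 °C
Reagents that add atoms: iodomethane, CI
Why: Alkylation of the lactone lithium enolate, which should take up iodomethane trans to the neighbouring alkenyl group (this center is planarised again in step 4).

Step 4
Reactants: 6 trans-methyl lactone
Product: 7 (3S,4S)-3-ethenyl-3-methyl-4-[(E)-2-(dimethylphenylsilyl)ethenyl]oxolan-2-one
Conditions: LiN(SiMe3)2, Pd2(dba)3 (2 mol %), P(tBu)3 (8 mol %), bromoethene (1 M in THF), toluene, 25 °C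
Reagents that add atoms: bromoethene, C=CBr
Why: Palladium-catalysed α-vinylation of a lactone enolate (enolate cross-coupling); coupling should occur on the face away from the neighbouring alkenyl group, so the vinyl group ends trans and the methyl cis to it and the quaternary center is fixed.

Step 5
Reactants: 7 methyl vinyl lactone; 8 2-iodocyclopent-2-en-1-one
Product: 10 (3S,4S)-3-methyl-3-[2-(5-oxocyclopent-1-en-1-yl)ethyl]-4-[(E)-2-(dimethylphenylsilyl)ethenyl]oxolan-2-one, via alkylborane 9 (not isolated)
Conditions: 9-BBN, THF, 25 °C; then 8, PdCl2(dppf) (5 mol %), AsPh3, Cs2CO3, DMF–H2O, 25 °C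
Reagents that add atoms: 9-borabicyclo[3.3.1]nonane, B1C2CCCC1CCC2
Why: 9-BBN should add to the monosubstituted vinyl group much faster than to the 1,2-disubstituted vinylsilane (anti-Markovnikov hydroboration), and the primary alkylborane then couples with the 2-iodoenone in a B-alkyl Suzuki–Miyaura reaction.

Step 6
Reactants: 10 enone lactone
Product: 11 (3S,4S)-3-[2-(5-hydroxy-5-isopropylcyclopent-1-en-1-yl)ethyl]-3-methyl-4-[(E)-2-(dimethylphenylsilyl)ethenyl]oxolan-2-one (both carbinol epimers)
Conditions: iPrMgCl, CeCl3, THF, –78 °C
Reagents that add atoms: isopropylmagnesium chloride, CC(C)[Mg]Cl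
Why: The organocerium reagent should add 1,2 to the enone carbonyl without enolisation and, at –78 °C, faster than to the lactone (carbonyl addition); the carbinol configuration is lost in step 7.

Step 7
Reactants: 11 tertiary allylic alcohol
Product: 13 tetracyclic silyl lactone (norbornene fused to ring B; silicon endo), via cyclopentadiene 12 (not isolated)
Conditions: TsOH·H2O (2 mol %), toluene, 25 °C; then BHT (cat.), high dilution, 185 °C, sealed tube
Reagents that add atoms: none
Why: Acid-catalysed dehydration gives the 1,2-dialkylcyclopentadiene, whose isomers equilibrate by 1,5-hydrogen shifts, and the isomer with the tether on a diene terminus should close ring B and the norbornene in an intramolecular Diels–Alder reaction; the trans-fused lactone allows one chair for ring B, the four-atom tether spans only the exo position and the (E)-alkene puts silicon endo, which together fix the four new centers.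

Step 8
Reactants: 13 cycloadduct
Product: 14 saturated silyl lactone (isopropyl endo)
Conditions: H2 (1 atm), Pd/C, EtOAc, 25 °C
Reagents that add atoms: none
Why: Heterogeneous hydrogenation of the strained norbornene double bond should occur from the exo face (the endo face is covered by the silyl-bearing bridge), which places the isopropyl group endo.

Step 9
Reactants: 14 saturated silyl lactone
Product: 15 endo alcohol lactone
Conditions: KBr, AcOOH, NaOAc, AcOH, 25 °C
Reagents that add atoms: peracetic acid, CC(=O)OO
Why: Tamao–Fleming oxidation of the phenyldimethylsilyl group (bromodesilylation of the phenyl ring, then peracid-induced shift from silicon to oxygen) replaces C–Si by C–OH with retention.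

Step 10
Reactants: 15 endo alcohol
Product: 16 endo methyl ether lactone
Conditions: NaH, MeI, THF, 0 to 25 °C
Reagents that add atoms: iodomethane, CI
Why: Williamson etherification of the secondary alkoxide; the lactone has no α-hydrogen and should not be affected.

Step 11
Reactants: 16 methyl ether lactone
Product: 17 diol (CH2OH on the quaternary methyl carbon and on the neighbouring ring-B CH)
Conditions: LiAlH4, THF, 0 to 25 °C
Reagents that add atoms: none
Why: Hydride reduction of the lactone to the 1,4-diol.

Step 12
Reactants: 17 diol
Product: 18 γ-lactol (hemiacetal carbon on the ring-B CH)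
Conditions: IBX, DMSO, 25 °C
Reagents that add atoms: none
Why: IBX should oxidise the less hindered primary alcohol (the other is neopentylic) and the hydroxy aldehyde closes to the γ-lactol, which IBX in DMSO does not oxidise further (selective diol-to-lactol oxidation).

Step 13
Reactants: 18 lactol
Product: 19 alkynol (ethynyl on the ring-B CH; CH2OH on the quaternary carbon)
Conditions: dimethyl (1-diazo-2-oxopropyl)phosphonate, K2CO3, MeOH, 25 °C
Reagents that add atoms: dimethyl (1-diazo-2-oxopropyl)phosphonate, CC(=O)C(=[N+]=[N-])P(=O)(OC)OC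
Why: Seyferth–Gilbert homologation with the Ohira–Bestmann reagent on the open hydroxy-aldehyde form gives the terminal alkyne; the trans (diequatorial) arrangement at the epimerisable CH is the stable one under the basic conditions.

Step 14
Reactants: 19 alkynol
Product: 20 4-alkynal (formyl on the quaternary carbon; ethynyl on the neighbouring CH)
Conditions: Dess–Martin periodinane, NaHCO3, CH2Cl2, 25 °C
Reagents that add atoms: none
Why: Dess–Martin oxidation of the neopentylic primary alcohol to the non-enolisable aldehyde.

Step 15
Reactants: 20 4-alkynal; 21 acetylene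
Product: 22 tetracyclic dienone (ring A as a 4-methylenecyclohex-2-enone)
Conditions: [Rh(dppe)]ClO4 (10 mol %, from [Rh(nbd)(dppe)]ClO4 and H2), C2H2 (1 atm, saturated solution), acetone, 25 °C
Reagents that add atoms: none
Why: Monovalent rhodium adds oxidatively into the formyl C–H bond, the acyl rhodium hydride adds across the neighbouring ethynyl group to give a five-membered acyl–alkenyl rhodacycle with an exocyclic methylene, acetylene inserts, and C–C reductive elimination from the seven-membered rhodacycle releases the dienone and the catalyst. The closest known reaction type is the rhodium-catalysed [4+2] annulation of 4-alkynals with alkynes. Ring A closes as a six-membered carbocycle in a formal [4+2] mode (formyl carbon, quaternary carbon, ring-B CH and inner alkyne carbon plus the two acetylene carbons) and is trans-fused to ring B because both reacting groups are equatorial. No new stereocenter is formed and the two ring-fusion centers are not touched, since the quaternary carbon cannot enolise and the CH stays sp3 throughout. The selectivity needed is annulation over intramolecular hydroacylation to the fused cyclopentenone and over acetylene oligomerisation; a saturated acetylene solution, the chelating dppe ligand and room temperature should favour interception of the five-membered rhodacycle, which cannot itself eliminate to a cyclobutanone.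

Step 16
Reactants: 22 dienone
Product: 23 β,γ-unsaturated ketone (ring A: C=O, CH2, CH=C(CH3))
Conditions: Li (2.2 equiv), NH3(l), THF, –78 °C; solid NH4Cl, –78 °C
Reagents that add atoms: none
Why: Dissolving-metal (Birch-type) reduction of the linear dienone should protonate the exocyclic terminus to give the extended dienolate, whose kinetic protonation at the α-carbon gives the β,γ-unsaturated ketone with the trisubstituted ring double bond.

Step 17
Reactants: 23 β,γ-unsaturated ketone
Product: 25 dihydroxy ketone (trans-diaxial diol), via epoxide 24 (not isolated)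
Conditions: mCPBA, NaHCO3, CH2Cl2, 0 °C; then HClO4 (cat.), THF–H2O, 0 °C
Reagents that add atoms: 3-chloroperbenzoic acid, OOC(=O)c1cccc(Cl)c1; water, O
Why: Prilezhaev epoxidation should occur on the face of the ring-A alkene opposite the axial angular methyl, and acid-catalysed opening follows the Fürst–Plattner rule with water attacking the tertiary carbon axially, which gives the trans-diaxial diol with both carbinol centers in the target configuration.

Step 18
Reactants: 25 dihydroxy ketone
Product: 27 alkenyl bromide (ring A: C(Br)=CH next to the quaternary carbon), via hydrazone 26 (not isolated)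
Conditions: N2H4·H2O, Et3N, EtOH, 80 °C; evaporation; then NBS, pyridine, 0 to 25 °C
Reagents that add atoms: hydrazine, NN; N-bromosuccinimide, BrN1C(=O)CCC1=O
Why: Condensation gives the hydrazone, which N-bromosuccinimide oxidises to the diazo compound and brominates to an α-bromo diazonium ion that loses nitrogen and a proton (Barton-type vinyl halide synthesis); elimination can go only toward the CH2 group because the other neighbour is quaternary.

Step 19
Reactants: 27 alkenyl bromide
Product: 28 CNP0130529.1
Conditions: Mn(dpm)3 (10 mol %), PhSiH3, tBuOOH, iPrOH, 25 °C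
Reagents that add atoms: none
Why: Manganese-catalysed hydrogen-atom-transfer hydrogenation (Mukaiyama-type) adds H• to the CH end of the bromoalkene, and the α-bromo radical should take up the second hydrogen axially, so that bromine ends equatorial (the more stable epimer) without loss of the C–Br bond.

**Compound list**

1 | ethynyl(dimethyl)phenylsilane | C#C[Si](C)(C)c1ccccc1 | starting material
2 | pinacolborane | B1OC(C)(C)C(C)(C)O1 | starting material
3 | (E)-dimethyl(phenyl)[2-(4,4,5,5-tetramethyl-1,3,2-dioxaborolan-2-yl)ethenyl]silane | C[Si](C)(/C=C/B1OC(C)(C)C(C)(C)O1)c1ccccc1 | intermediate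
4 | furan-2(5H)-one | O=C1OCC=C1 | starting material
5 | (R)-4-[(E)-2-(dimethylphenylsilyl)ethenyl]oxolan-2-one | O=C1OC[C@H](C1)/C=C/[Si](C)(C)c1ccccc1 | intermediate
6 | (3S,4R)-3-methyl-4-[(E)-2-(dimethylphenylsilyl)ethenyl]oxolan-2-one (methyl trans to the alkenyl group) | C[C@@H]1C(=O)OC[C@H]1/C=C/[Si](C)(C)c1ccccc1 | intermediate
7 | (3S,4S)-3-ethenyl-3-methyl-4-[(E)-2-(dimethylphenylsilyl)ethenyl]oxolan-2-one (ethenyl trans, methyl cis to the silylethenyl group) | C=C[C@]1(C)C(=O)OC[C@H]1/C=C/[Si](C)(C)c1ccccc1 | intermediate
8 | 2-iodocyclopent-2-en-1-one | O=C1CCC=C1I | starting material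
9 | B-alkyl-9-BBN adduct of 7 (boron on the terminal carbon of the former ethenyl group; not isolated) | C(CB1C2CCCC1CCC2)[C@]1(C)C(=O)OC[C@H]1/C=C/[Si](C)(C)c1ccccc1 | intermediate
10 | (3S,4S)-3-methyl-3-[2-(5-oxocyclopent-1-en-1-yl)ethyl]-4-[(E)-2-(dimethylphenylsilyl)ethenyl]oxolan-2-one | O=C1CCC=C1CC[C@]1(C)C(=O)OC[C@H]1/C=C/[Si](C)(C)c1ccccc1 | intermediate
11 | (3S,4S)-3-[2-(5-hydroxy-5-isopropylcyclopent-1-en-1-yl)ethyl]-3-methyl-4-[(E)-2-(dimethylphenylsilyl)ethenyl]oxolan-2-one (both carbinol epimers) | CC(C)C1(O)CCC=C1CC[C@]1(C)C(=O)OC[C@H]1/C=C/[Si](C)(C)c1ccccc1 | intermediate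
12 | (3S,4S)-3-[2-(2-isopropylcyclopenta-1,3-dien-1-yl)ethyl]-3-methyl-4-[(E)-2-(dimethylphenylsilyl)ethenyl]oxolan-2-one (reacting diene isomer; not isolated) | CC(C)C1=C(CC[C@]2(C)C(=O)OC[C@H]2/C=C/[Si](C)(C)c3ccccc3)CC=C1 | intermediate
13 | tetracyclic silyl lactone (norbornene with isopropyl on the alkene carbon next to the quaternary bridgehead; ring B fused to that bridgehead and the adjacent CH on the exo side; PhMe2Si endo; γ-lactone trans-fused to ring B with the methyl on its α-carbon) | C[Si](C)(c1ccccc1)[C@H]1[C@H]2C=C(C(C)C)[C@]3(CC[C@@]4(C)[C@H]([C@H]13)COC4=O)C2 | intermediate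
14 | saturated silyl lactone (as 13 with the norbornene reduced; isopropyl endo) | C[Si](C)(c1ccccc1)[C@H]1[C@H]2C[C@@H](C(C)C)[C@]3(CC[C@@]4(C)[C@H]([C@H]13)COC4=O)C2 | intermediate
15 | endo alcohol lactone (OH in place of silicon, same configuration) | O[C@H]1[C@H]2C[C@@H](C(C)C)[C@]3(CC[C@@]4(C)[C@H]([C@H]13)COC4=O)C2 | intermediate
16 | endo methyl ether lactone | CO[C@H]1[C@H]2C[C@@H](C(C)C)[C@]3(CC[C@@]4(C)[C@H]([C@H]13)COC4=O)C2 | intermediate
17 | diol (CH2OH on the quaternary methyl carbon and on the neighbouring ring-B CH, trans) | CO[C@H]1[C@H]2C[C@@H](C(C)C)[C@]3(CC[C@@](CO)(C)[C@H]([C@H]13)CO)C2 | intermediate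
18 | γ-lactol (hemiacetal carbon on the ring-B CH; ring oxygen on the CH2 of the quaternary carbon; both anomers) | CO[C@H]1[C@H]2C[C@@H](C(C)C)[C@]3(CC[C@@]4(C)[C@H]([C@H]13)C(O)OC4)C2 | intermediate
19 | alkynol (ethynyl on the ring-B CH; CH2OH on the quaternary carbon) | CO[C@H]1[C@H]2C[C@@H](C(C)C)[C@]3(CC[C@@](CO)(C)[C@H]([C@H]13)C#C)C2 | intermediate
20 | 4-alkynal (formyl on the quaternary methyl carbon; ethynyl on the neighbouring CH, trans) | CO[C@H]1[C@H]2C[C@@H](C(C)C)[C@]3(CC[C@@](C=O)(C)[C@H]([C@H]13)C#C)C2 | intermediate
21 | acetylene (ethyne) | C#C | starting material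
22 | tetracyclic dienone (ring A: C=O next to the quaternary carbon, CH=CH, then C(=CH2) on the ring-fusion CH) | CO[C@H]1[C@H]2C[C@@H](C(C)C)[C@]3(CC[C@@]4(C)[C@H]([C@H]13)C(=C)C=CC4=O)C2 | intermediate
23 | β,γ-unsaturated ketone (ring A: C=O, CH2, CH=C(CH3)) | CO[C@H]1[C@H]2C[C@@H](C(C)C)[C@]3(CC[C@@]4(C)[C@H]([C@H]13)C(C)=CCC4=O)C2 | intermediate
24 | ring-A epoxide (oxygen on the face opposite the angular methyl; not isolated) | CO[C@H]1[C@H]2C[C@@H](C(C)C)[C@]3(CC[C@@]4(C)[C@H]([C@H]13)[C@@]5(C)O[C@H]5CC4=O)C2 | intermediate
25 | dihydroxy ketone (trans-diaxial diol; tertiary OH on the face of the angular methyl, secondary OH on the opposite face) | CO[C@H]1[C@H]2C[C@@H](C(C)C)[C@]3(CC[C@@]4(C)[C@H]([C@H]13)[C@](C)(O)[C@@H](O)CC4=O)C2 | intermediate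
26 | hydrazone of 25 (not isolated) | CO[C@H]1[C@H]2C[C@@H](C(C)C)[C@]3(CC[C@@]4(C)[C@H]([C@H]13)[C@](C)(O)[C@@H](O)CC4=NN)C2 | intermediate
27 | alkenyl bromide (ring A: C(Br)=CH next to the quaternary carbon) | CO[C@H]1[C@H]2C[C@@H](C(C)C)[C@]3(CC[C@@]4(C)[C@H]([C@H]13)[C@](C)(O)[C@@H](O)C=C4Br)C2 | intermediate
28 | CNP0130529.1 | CO[C@H]1[C@H]2C[C@@H](C(C)C)[C@]3(CC[C@@]4(C)[C@H]([C@H]13)[C@](C)(O)[C@@H](O)C[C@@H]4Br)C2 | target

**Step count and risks**

Total step count: 19. Longest linear sequence: 19 steps (1 to 28).

The three steps most likely to fail: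

Step 15. Interception of the five-membered acyl rhodacycle by acetylene may be slower than its isomerisation and intramolecular hydroacylation to the fused cyclopentenone, and acetylene may oligomerise on the cationic rhodium center. The fallback closes ring A by olefin metathesis; it sets out from 19 and comes back at 23. Zirconium-catalysed methylalumination of the alkyne (AlMe3, Cp2ZrCl2, CH2Cl2) would give the alkenylalane F1, protonated on work-up to the isopropenyl alcohol F2. Dess–Martin oxidation would give the isopropenyl aldehyde F3 and allylmagnesium bromide the homoallylic alcohol F4 (either epimer). Ring-closing metathesis with the second-generation Grubbs catalyst RuCl2(=CHPh)(H2IMes)(PCy3) would give the ring-A cyclohexenol F5, and buffered Dess–Martin oxidation the β,γ-unsaturated ketone 23, from which step 17 follows.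

Step 7. Cycloaddition through the tetrasubstituted diene terminus with an unactivated vinylsilane may be slower than diene dimerisation or than cycloaddition of minor diene isomers, with loss of regiocontrol. The fallback changes the dienophile to an alkenylboronate, which reacts at lower temperature and also changes how the ring oxygen is introduced; it sets out from 10 and comes back at 15. Iododesilylation with N-iodosuccinimide in MeCN (retention) would give the (E)-alkenyl iodide enone F6, and iPrMgCl/CeCl3 the tertiary alcohol alkenyl iodide F7. Miyaura borylation (B2pin2, PdCl2(dppf), KOPh) would give the (E)-alkenylboronate alcohol F8. Dehydration with TsOH and heating at about 120 °C would give, via the cyclopentadiene boronate F9 (not isolated), the endo-boryl cycloadduct F10. Hydrogenation over Pd/C would give the saturated endo boronate F11, and NaBO3 would oxidise it with retention to the endo alcohol 15, from which step 10 follows.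

Step 18. The β-hydroxy ketone may undergo retro-aldol cleavage or dehydration during hydrazone formation, and the α-bromo cation next to the quaternary carbon may rearrange. The fallback goes through the enol triflate; it sets out from 25 and comes back at 27. Triethylsilyl triflate and 2,6-lutidine would give the bis(triethylsilyl) ether F12. KN(SiMe3)2 and Comins' reagent at –78 °C would give the enol triflate F13 (enolisation is possible only away from the quaternary carbon, and the low temperature guards against β-elimination). Nickel-catalysed triflate–bromide exchange (Ni(cod)2, LiBr, DMA–THF) would give the bis(triethylsilyl) alkenyl bromide F14, and HF·pyridine would remove both silyl groups to give 27.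

Further compounds
F1 | step 15 | alkenylalane from methylalumination of 19 (not isolated) | CO[C@H]1[C@H]2C[C@@H](C(C)C)[C@]3(CC[C@@](CO[Al](C)C)(C)[C@H]([C@H]13)/C(C)=C/[Al](C)C)C2
F2 | step 15 | isopropenyl alcohol | CO[C@H]1[C@H]2C[C@@H](C(C)C)[C@]3(CC[C@@](CO)(C)[C@H]([C@H]13)C(C)=C)C2
F3 | step 15 | isopropenyl aldehyde | CO[C@H]1[C@H]2C[C@@H](C(C)C)[C@]3(CC[C@@](C=O)(C)[C@H]([C@H]13)C(C)=C)C2
F4 | step 15 | homoallylic alcohol (either carbinol epimer) | CO[C@H]1[C@H]2C[C@@H](C(C)C)[C@]3(CC[C@@](C(O)CC=C)(C)[C@H]([C@H]13)C(C)=C)C2
F5 | step 15 | ring-A cyclohexenol | CO[C@H]1[C@H]2C[C@@H](C(C)C)[C@]3(CC[C@@]4(C)[C@H]([C@H]13)C(C)=CCC4O)C2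
F6 | step 7 | (E)-alkenyl iodide enone | O=C1CCC=C1CC[C@]1(C)C(=O)OC[C@H]1/C=C/I
F7 | step 7 | tertiary alcohol alkenyl iodide | CC(C)C1(O)CCC=C1CC[C@]1(C)C(=O)OC[C@H]1/C=C/I
F8 | step 7 | (E)-alkenylboronate alcohol | CC(C)C1(O)CCC=C1CC[C@]1(C)C(=O)OC[C@H]1/C=C/B1OC(C)(C)C(C)(C)O1
F9 | step 7 | cyclopentadiene boronate (not isolated) | CC(C)C1=C(CC[C@]2(C)C(=O)OC[C@H]2/C=C/B2OC(C)(C)C(C)(C)O2)CC=C1
F10 | step 7 | endo-boryl cycloadduct | CC1(C)OB(OC1(C)C)[C@H]1[C@H]2C=C(C(C)C)[C@]3(CC[C@@]4(C)[C@H]([C@H]13)COC4=O)C2
F11 | step 7 | saturated endo boronate | CC1(C)OB(OC1(C)C)[C@H]1[C@H]2C[C@@H](C(C)C)[C@]3(CC[C@@]4(C)[C@H]([C@H]13)COC4=O)C2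
F12 | step 18 | bis(triethylsilyl) ether of 25 | CO[C@H]1[C@H]2C[C@@H](C(C)C)[C@]3(CC[C@@]4(C)[C@H]([C@H]13)[C@](C)(O[Si](CC)(CC)CC)[C@@H](O[Si](CC)(CC)CC)CC4=O)C2
F13 | step 18 | enol triflate | CO[C@H]1[C@H]2C[C@@H](C(C)C)[C@]3(CC[C@@]4(C)[C@H]([C@H]13)[C@](C)(O[Si](CC)(CC)CC)[C@@H](O[Si](CC)(CC)CC)C=C4OS(=O)(=O)C(F)(F)F)C2
F14 | step 18 | bis(triethylsilyl) alkenyl bromide | CO[C@H]1[C@H]2C[C@@H](C(C)C)[C@]3(CC[C@@]4(C)[C@H]([C@H]13)[C@](C)(O[Si](CC)(CC)CC)[C@@H](O[Si](CC)(CC)CC)C=C4Br)C2
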